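**Plan**

1. Retrosynthetic cuts: the ester C–O bond between the ring A cinnamoyl carbonyl and O2 of the danshensu unit; the ring C aryl–CH2 bond of that unit; the enol ether C=C between ring B's benzylic CH and the aryloxy-bearing carbon; the ring A cinnamate C=C; the ring A O3–CH2 bond.
2. Enabling feature: the CH2 on ring C (C3 of the danshensu unit) adjoins the oxygen-bearing stereocentre C2, which carries the C1 carboxyl. This C1–C2(O)–C3 triad is C1–C3 of (R)-malic acid, so C3 can be joined to ring C as a radical once the C4 carboxyl has left as CO2.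
3. Forward, ring C arm: malic acid acetonide, N-hydroxyphthalimide ester, nickel-catalysed decarboxylative arylation with the ring C arylzinc, acid hydrolysis to (R)-danshensu, triple O-allylation.
4. Forward, ring A/B arm: 4-O-allylation of 3,4-dihydroxybenzaldehyde, O3-alkylation with allyl bromoacetate, Wittig olefination, aldol addition to the ring B aldehyde, dehydration to the enol ether, release of the cinnamic acid.
5. The arms are joined by esterification and all seven allyl groups are removed in one palladium-catalysed step. No skeletal ring is formed: the three benzene rings are bought and the dioxolanone is temporary.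
6. Stereochemistry: the R centre is C2 of (R)-malic acid and no bond to it is ever broken; the E cinnamate comes from a stabilised ylide and the Z enol ether from a thermodynamically controlled elimination.

Key step: step 5

Assumption: the target is read from the SMILES as 2R in the danshensu unit, E in the ring A cinnamate and Z in the enol ether (ring B cis to the aryloxy oxygen); (R)-malic acid, allyl bromoacetate and tert-butyl (triphenylphosphoranylidene)acetate are taken as purchasable.

**Route**

Step 1
Reactants: 1 (R)-malic acid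
Product: 2 (R)-2-(2,2-dimethyl-5-oxo-1,3-dioxolan-4-yl)acetic acid
Conditions: 2,2-dimethoxypropane, TsOH·H2O (cat.), rt
Reagents that add atoms: 2,2-dimethoxypropane, COC(C)(C)OC
Why: Acid-catalysed transacetalisation (acetonide formation) ties the C2 hydroxyl and the C1 carboxyl into the favoured five-membered 1,3-dioxolan-4-one, leaves the C4 carboxyl free and does not touch the C2–H bond.

Step 2
Reactants: 2 (R)-2-(2,2-dimethyl-5-oxo-1,3-dioxolan-4-yl)acetic acid; 3 N-hydroxyphthalimide
Product: 4 1,3-dioxoisoindolin-2-yl (R)-2-(2,2-dimethyl-5-oxo-1,3-dioxolan-4-yl)acetate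
Conditions: N,N'-diisopropylcarbodiimide (DIC), DMAP (cat.), CH2Cl2, 0 °C to rt
Reagents that add atoms: none
Why: Carbodiimide (Steglich-type) esterification of the single free carboxyl with the N-hydroxy imide should give the redox-active ester under neutral conditions that spare the dioxolanone.

Step 3
Reactants: 5 4-bromocatechol
Product: 6 4-bromo-1,2-bis(methoxymethoxy)benzene
Conditions: MOMCl, i-Pr2NEt, CH2Cl2, 0 °C to rt
Reagents that add atoms: chloromethyl methyl ether, COCCl
Why: Williamson-type O-alkylation of both phenols gives methoxymethyl ethers that withstand the organometallic steps and are later removed with aqueous acid.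

Step 4
Reactants: 6 4-bromo-1,2-bis(methoxymethoxy)benzene
Product: 8 [3,4-bis(methoxymethoxy)phenyl]zinc chloride, via [3,4-bis(methoxymethoxy)phenyl]lithium 7 (not isolated)
Conditions: n-BuLi, THF, −78 °C; then ZnCl2 (1.0 M in THF), −78 °C to rt; solution titrated and used directly
Reagents that add atoms: zinc chloride, Cl[Zn]Cl
Why: Bromine–lithium exchange followed by transmetalation to zinc, run cold and quenched at once with ZnCl2 so that the lithium cannot migrate to a position ortho to a MOM ether.

Step 5
Reactants: 4 1,3-dioxoisoindolin-2-yl (R)-2-(2,2-dimethyl-5-oxo-1,3-dioxolan-4-yl)acetate; 8 [3,4-bis(methoxymethoxy)phenyl]zinc chloride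
Product: 9 (R)-5-[3,4-bis(methoxymethoxy)benzyl]-2,2-dimethyl-1,3-dioxolan-4-one
Conditions: NiCl2(dme) (20 mol%; dme = 1,2-dimethoxyethane), 4,4'-di-tert-butyl-2,2'-bipyridine (40 mol%), 8 (3 equiv), THF/DMF, rt
Reagents that add atoms: none
Why: The bipyridine-ligated nickel catalyst is arylated by 8, and the resulting aryl complex of monovalent nickel passes one electron to the phthalimide ester of 4, whose radical anion breaks at the N–O bond and extrudes CO2 to leave a primary radical at C3 of the malic skeleton; this radical is captured at nickel and reductive elimination from the trivalent aryl(alkyl)nickel species makes the C3–ring C bond. The closest known reaction type is the nickel-catalysed decarboxylative Negishi-type coupling of N-hydroxyphthalimide esters with arylzinc halides, which is established for primary alkyl acids. No ring is closed and no stereocentre is created: the R centre at C2 comes unchanged from 1, because the radical lies on the neighbouring carbon and neither the C2–H nor the C2–O bond is broken. The step needs the radical to arise only at C3 and the C2–O bond to survive; the first is secured by the dioxolanone, which locks the C1 carboxyl and the hydroxyl so that C4 is the only carboxyl able to carry the redox-active ester, the second by the reluctance of a carbon radical to expel a β-alkoxy group and by reductive elimination from the bipyridine complex outpacing β-oxygen elimination at nickel. The arylzinc chloride is too weak a nucleophile and base to open the dioxolanone or remove the C2 proton, and the MOM ethers are inert.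

Step 6
Reactants: 9 (R)-5-[3,4-bis(methoxymethoxy)benzyl]-2,2-dimethyl-1,3-dioxolan-4-one
Product: 10 (R)-3-(3,4-dihydroxyphenyl)-2-hydroxypropanoic acid ((R)-danshensu)
Conditions: 2 M aq. HCl/THF (1:1), 50 °C, argon; EtOAc extraction, crude used at once
Reagents that add atoms: none
Why: Acid-catalysed acetal hydrolysis: the ketal carbon of the dioxolanone and both MOM acetals ionise to oxocarbenium ions that water traps, its oxygen leaving in acetone and formaldehyde, so hydroxy acid and catechol are freed in one operation without any bond to C2 being broken.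

Step 7
Reactants: 10 (R)-danshensu
Product: 11 allyl (R)-3-[3,4-bis(allyloxy)phenyl]-2-hydroxypropanoate
Conditions: allyl bromide (3.3 equiv), K2CO3, DMF, rt, argon
Reagents that add atoms: allyl bromide, C=CCBr
Why: Williamson alkylation under carbonate: K2CO3 ionises only the carboxylic acid and the two phenols, so three allyl groups go on while the secondary C2 hydroxyl stays free for the later esterification.

Step 8
Reactants: 12 3,4-dihydroxybenzaldehyde
Product: 13 3,4-bis(allyloxy)benzaldehyde
Conditions: allyl bromide (2.5 equiv), K2CO3, DMF, rt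
Reagents that add atoms: allyl bromide, C=CCBr
Why: Williamson etherification of both phenols provides the ring B aldehyde in the protecting-group pattern used for the whole route.

Step 9
Reactants: 12 3,4-dihydroxybenzaldehyde
Product: 14 4-(allyloxy)-3-hydroxybenzaldehyde
Conditions: allyl bromide (1.05 equiv), NaHCO3, DMF, 40 °C
Reagents that add atoms: allyl bromide, C=CCBr
Why: Regioselective Williamson mono-alkylation: the 4-hydroxyl, para to the formyl group, is the more acidic phenol and is the one ionised by the weak base, so the 3-hydroxyl of ring A stays free.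

Step 10
Reactants: 14 4-(allyloxy)-3-hydroxybenzaldehyde; 15 allyl bromoacetate
Product: 16 allyl 2-[2-(allyloxy)-5-formylphenoxy]acetate
Conditions: K2CO3, acetone, reflux
Reagents that add atoms: none
Why: Williamson etherification (SN2 at the α-bromo ester) attaches to O3 of ring A the two-carbon unit that becomes the enol ether carbon and its carboxyl.

Step 11
Reactants: 16 allyl 2-[2-(allyloxy)-5-formylphenoxy]acetate; 17 tert-butyl (triphenylphosphoranylidene)acetate
Product: 18 tert-butyl (E)-3-{4-(allyloxy)-3-[2-(allyloxy)-2-oxoethoxy]phenyl}acrylate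
Conditions: toluene, 80 °C
Reagents that add atoms: none
Why: Wittig olefination with a stabilised ylide should give the E cinnamate, and the tert-butyl ester is chosen because acid removes it in the presence of the allyl ester.

Step 12
Reactants: 18 tert-butyl (E)-3-{4-(allyloxy)-3-[2-(allyloxy)-2-oxoethoxy]phenyl}acrylate; 13 3,4-bis(allyloxy)benzaldehyde
Product: 20 allyl 3-[3,4-bis(allyloxy)phenyl]-2-{2-(allyloxy)-5-[(E)-3-(tert-butoxy)-3-oxoprop-1-enyl]phenoxy}-3-hydroxypropanoate (diastereomer mixture), via lithium enolate 19 (not isolated)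
Conditions: LiN(i-Pr)2 (1.1 equiv), THF, −78 °C, 20 min; then 13, −78 °C; AcOH quench at −78 °C
Reagents that add atoms: none
Why: Aldol addition of a lithium aryloxyacetate enolate to a non-enolisable dialkoxybenzaldehyde, a well-established pairing; the two new stereocentres form as a mixture that is irrelevant because both are erased in step 13, and the cold acidic quench forestalls Claisen rearrangement of the allyl ester enolate.

Step 13
Reactants: 20 allyl 3-[3,4-bis(allyloxy)phenyl]-2-{2-(allyloxy)-5-[(E)-3-(tert-butoxy)-3-oxoprop-1-enyl]phenoxy}-3-hydroxypropanoate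
Product: 22 allyl (Z)-3-[3,4-bis(allyloxy)phenyl]-2-{2-(allyloxy)-5-[(E)-3-(tert-butoxy)-3-oxoprop-1-enyl]phenoxy}acrylate, via mesylate 21 (not isolated)
Conditions: MsCl, Et3N, CH2Cl2, 0 °C; then DBU, 0 °C to rt
Reagents that add atoms: none
Why: Mesylation and base-induced elimination (E1cB through the ester enolate): both diastereomers should converge on the conjugated enol ether, and the Z isomer, with ring B trans to the ester and cis to the aryloxy oxygen, is expected to prevail as the more stable one.

Step 14
Reactants: 22 allyl (Z)-3-[3,4-bis(allyloxy)phenyl]-2-{2-(allyloxy)-5-[(E)-3-(tert-butoxy)-3-oxoprop-1-enyl]phenoxy}acrylate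
Product: 23 (E)-3-[4-(allyloxy)-3-({(Z)-1-(allyloxycarbonyl)-2-[3,4-bis(allyloxy)phenyl]vinyl}oxy)phenyl]acrylic acid
Conditions: CF3CO2H/CH2Cl2 (1:3), anisole, 0 °C to rt
Reagents that add atoms: none
Why: Acidolysis of the tert-butyl ester (loss of isobutene through the tert-butyl cation, anisole as cation trap) frees the cinnamic acid while the allyl ester, the aryl allyl ethers and the ester-deactivated enol ether should be left alone.

Step 15
Reactants: 23 (E)-3-[4-(allyloxy)-3-({(Z)-1-(allyloxycarbonyl)-2-[3,4-bis(allyloxy)phenyl]vinyl}oxy)phenyl]acrylic acid; 11 allyl (R)-3-[3,4-bis(allyloxy)phenyl]-2-hydroxypropanoate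
Product: 24 allyl (R)-3-[3,4-bis(allyloxy)phenyl]-2-({(E)-3-[4-(allyloxy)-3-({(Z)-1-(allyloxycarbonyl)-2-[3,4-bis(allyloxy)phenyl]vinyl}oxy)phenyl]acryloyl}oxy)propanoate (hepta-allyl salvianolic acid H)
Conditions: EDC·HCl, DMAP (0.2 equiv), CH2Cl2, 0 °C to rt
Reagents that add atoms: none
Why: Steglich esterification of the conjugated acid with the only free hydroxyl of 11; the alcohol oxygen is acylated without any bond to C2 being broken, so the R configuration is retained.

Step 16
Reactants: 24 hepta-allyl salvianolic acid H
Product: 25 salvianolic acid H, (R)-2-({(E)-3-[3-({(Z)-1-carboxy-2-(3,4-dihydroxyphenyl)vinyl}oxy)-4-hydroxyphenyl]acryloyl}oxy)-3-(3,4-dihydroxyphenyl)propanoic acid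
Conditions: Pd(PPh3)4 (10 mol%), morpholine (20 equiv), THF, rt, argon; then dilute aq. HCl work-up
Reagents that add atoms: none
Why: Tsuji–Trost deallylation: zerovalent palladium ionises the two allyl esters and five aryl allyl ethers to π-allyl complexes that morpholine intercepts, releasing acids and phenols under near-neutral conditions that should spare the cinnamate ester, the enol ether and the stereocentre.

**Compound list**

1 | (R)-malic acid | O[C@H](CC(=O)O)C(=O)O | starting material
2 | (R)-2-(2,2-dimethyl-5-oxo-1,3-dioxolan-4-yl)acetic acid | CC1(C)O[C@H](CC(=O)O)C(=O)O1 | intermediate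
3 | N-hydroxyphthalimide | ON1C(=O)c2ccccc2C1=O | starting material
4 | 1,3-dioxoisoindolin-2-yl (R)-2-(2,2-dimethyl-5-oxo-1,3-dioxolan-4-yl)acetate | CC1(C)O[C@H](CC(=O)ON2C(=O)c3ccccc3C2=O)C(=O)O1 | intermediate
5 | 4-bromocatechol | Oc1ccc(Br)cc1O | starting material
6 | 4-bromo-1,2-bis(methoxymethoxy)benzene | COCOc1ccc(Br)cc1OCOC | intermediate
7 | [3,4-bis(methoxymethoxy)phenyl]lithium (not isolated) | [Li]c1ccc(OCOC)c(OCOC)c1 | intermediate
8 | [3,4-bis(methoxymethoxy)phenyl]zinc chloride | Cl[Zn]c1ccc(OCOC)c(OCOC)c1 | intermediate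
9 | (R)-5-[3,4-bis(methoxymethoxy)benzyl]-2,2-dimethyl-1,3-dioxolan-4-one | CC1(C)O[C@H](Cc2ccc(OCOC)c(OCOC)c2)C(=O)O1 | intermediate
10 | (R)-3-(3,4-dihydroxyphenyl)-2-hydroxypropanoic acid ((R)-danshensu) | O[C@H](Cc1ccc(O)c(O)c1)C(=O)O | intermediate
11 | allyl (R)-3-[3,4-bis(allyloxy)phenyl]-2-hydroxypropanoate | O[C@H](Cc1ccc(OCC=C)c(OCC=C)c1)C(=O)OCC=C | intermediate
12 | 3,4-dihydroxybenzaldehyde | O=Cc1ccc(O)c(O)c1 | starting material
13 | 3,4-bis(allyloxy)benzaldehyde | O=Cc1ccc(OCC=C)c(OCC=C)c1 | intermediate
14 | 4-(allyloxy)-3-hydroxybenzaldehyde | O=Cc1ccc(OCC=C)c(O)c1 | intermediate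
15 | allyl bromoacetate | C=CCOC(=O)CBr | starting material
16 | allyl 2-[2-(allyloxy)-5-formylphenoxy]acetate | O=Cc1ccc(OCC=C)c(OCC(=O)OCC=C)c1 | intermediate
17 | tert-butyl (triphenylphosphoranylidene)acetate | CC(C)(C)OC(=O)C=P(c1ccccc1)(c1ccccc1)c1ccccc1 | starting material
18 | tert-butyl (E)-3-{4-(allyloxy)-3-[2-(allyloxy)-2-oxoethoxy]phenyl}acrylate | CC(C)(C)OC(=O)/C=C/c1ccc(OCC=C)c(OCC(=O)OCC=C)c1 | intermediate
19 | lithium enolate of 18 at the aryloxyacetate carbon (not isolated; enolate geometry undefined) | CC(C)(C)OC(=O)/C=C/c1ccc(OCC=C)c(OC=C(O[Li])OCC=C)c1 | intermediate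
20 | allyl 3-[3,4-bis(allyloxy)phenyl]-2-{2-(allyloxy)-5-[(E)-3-(tert-butoxy)-3-oxoprop-1-enyl]phenoxy}-3-hydroxypropanoate (syn/anti mixture, racemic at C2 and C3) | CC(C)(C)OC(=O)/C=C/c1ccc(OCC=C)c(OC(C(=O)OCC=C)C(O)c2ccc(OCC=C)c(OCC=C)c2)c1 | intermediate
21 | 3-O-methanesulfonate of 20 (not isolated; diastereomer mixture) | CC(C)(C)OC(=O)/C=C/c1ccc(OCC=C)c(OC(C(=O)OCC=C)C(OS(C)(=O)=O)c2ccc(OCC=C)c(OCC=C)c2)c1 | intermediate
22 | allyl (Z)-3-[3,4-bis(allyloxy)phenyl]-2-{2-(allyloxy)-5-[(E)-3-(tert-butoxy)-3-oxoprop-1-enyl]phenoxy}acrylate | CC(C)(C)OC(=O)/C=C/c1ccc(OCC=C)c(O/C(=C\c2ccc(OCC=C)c(OCC=C)c2)C(=O)OCC=C)c1 | intermediate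
23 | (E)-3-[4-(allyloxy)-3-({(Z)-1-(allyloxycarbonyl)-2-[3,4-bis(allyloxy)phenyl]vinyl}oxy)phenyl]acrylic acid | OC(=O)/C=C/c1ccc(OCC=C)c(O/C(=C\c2ccc(OCC=C)c(OCC=C)c2)C(=O)OCC=C)c1 | intermediate
24 | allyl (R)-3-[3,4-bis(allyloxy)phenyl]-2-({(E)-3-[4-(allyloxy)-3-({(Z)-1-(allyloxycarbonyl)-2-[3,4-bis(allyloxy)phenyl]vinyl}oxy)phenyl]acryloyl}oxy)propanoate | O=C(/C=C/c1ccc(OCC=C)c(O/C(=C\c2ccc(OCC=C)c(OCC=C)c2)C(=O)OCC=C)c1)O[C@H](Cc1ccc(OCC=C)c(OCC=C)c1)C(=O)OCC=C | intermediate
25 | salvianolic acid H | O=C(/C=C/c1ccc(O)c(O/C(=C\c2ccc(O)c(O)c2)C(=O)O)c1)O[C@H](Cc1ccc(O)c(O)c1)C(=O)O | target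

**Count and risks**

Total step count: 16. Longest linear sequence: 8 steps (12 → 14 → 16 → 18 → 20 → 22 → 23 → 24 → 25, steps 9 to 16); the ring C arm reaches 25 in 7 steps from 1 or from 5.

Steps most likely to fail:

Step 5. The primary radical may be captured too slowly by nickel, so that hydrogen abstraction, dimerisation or loss of the β-oxygen at the alkylnickel stage take over, or the arylzinc may attack the activated ester. The fallback sets out from 6 and returns at 10, making the aryl–CH2 bond by epoxide opening instead of radical coupling. Bromide 6 is converted with Mg turnings in THF into [3,4-bis(methoxymethoxy)phenyl]magnesium bromide F1. Under CuI catalysis (10 mol%, THF, −30 °C) F1 opens purchased methyl (R)-oxirane-2-carboxylate (COC(=O)[C@H]1CO1) at its CH2 carbon to give methyl (R)-3-[3,4-bis(methoxymethoxy)phenyl]-2-hydroxypropanoate F2. The stereocentre is bought with the epoxide and takes no part in the reaction. Saponification (LiOH, THF/water, 0 °C) followed by acidification with aqueous HCl at 50 °C should remove the methyl ester and the MOM groups and deliver 10.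

Step 12. Conjugate addition of the lithium enolate to the cinnamate of a second molecule, or Claisen rearrangement of the allyl ester enolate, may compete with aldol addition. The fallback sets out from 18 and returns at 22, bypassing 20; it condenses through an anhydride enolate instead of a lithium enolate. LiOH in THF/water at 0 °C hydrolyses the reactive allyl aryloxyacetate of 18 and spares the tert-butyl ester, giving 2-{2-(allyloxy)-5-[(E)-3-(tert-butoxy)-3-oxoprop-1-enyl]phenoxy}acetic acid F3. A Perkin–Oglialoro condensation of F3 with 13 (Ac2O, Et3N, 110 °C, aqueous work-up) should give, under thermodynamic control, (Z)-3-[3,4-bis(allyloxy)phenyl]-2-{2-(allyloxy)-5-[(E)-3-(tert-butoxy)-3-oxoprop-1-enyl]phenoxy}acrylic acid F4. Allyl bromide and K2CO3 in DMF then re-esterify F4 to 22.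

Step 13. The elimination may not converge fully, giving poor E/Z control at the enol ether. The fallback sets out from 20 and returns at 22, setting the geometry in a separate equilibration. 20 is dehydrated as in step 13 without regard to selectivity. The unwanted isomer, allyl (E)-3-[3,4-bis(allyloxy)phenyl]-2-{2-(allyloxy)-5-[(E)-3-(tert-butoxy)-3-oxoprop-1-enyl]phenoxy}acrylate F5, alone or in the mixture, is then treated with I2 (5 mol%) in toluene at 80 °C under visible light. Reversible iodine-atom addition to the enol ether double bond should funnel F5 into the more stable Z isomer 22.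

**Further compounds**

F1 | step 5 | [3,4-bis(methoxymethoxy)phenyl]magnesium bromide | Br[Mg]c1ccc(OCOC)c(OCOC)c1
F2 | step 5 | methyl (R)-3-[3,4-bis(methoxymethoxy)phenyl]-2-hydroxypropanoate | COC(=O)[C@H](O)Cc1ccc(OCOC)c(OCOC)c1
F3 | step 12 | 2-{2-(allyloxy)-5-[(E)-3-(tert-butoxy)-3-oxoprop-1-enyl]phenoxy}acetic acid | CC(C)(C)OC(=O)/C=C/c1ccc(OCC=C)c(OCC(=O)O)c1
F4 | step 12 | (Z)-3-[3,4-bis(allyloxy)phenyl]-2-{2-(allyloxy)-5-[(E)-3-(tert-butoxy)-3-oxoprop-1-enyl]phenoxy}acrylic acid | CC(C)(C)OC(=O)/C=C/c1ccc(OCC=C)c(O/C(=C\c2ccc(OCC=C)c(OCC=C)c2)C(=O)O)c1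
F5 | step 13 | allyl (E)-3-[3,4-bis(allyloxy)phenyl]-2-{2-(allyloxy)-5-[(E)-3-(tert-butoxy)-3-oxoprop-1-enyl]phenoxy}acrylate | CC(C)(C)OC(=O)/C=C/c1ccc(OCC=C)c(O/C(=C/c2ccc(OCC=C)c(OCC=C)c2)C(=O)OCC=C)c1
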